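**Strategy.** Everything rests on cutting the oxolane (O1, C2 carrying ring A, C3 carrying C9H2OAc, C4 carrying C7'H2–ring B, C5H2) at C3–C4 and at C7'–ring B. Because C3 is flanked only by oxygen-bearing carbons and O1–C5–C4=C7' can be an O-allyl group, a C3 radical should close 5-exo onto C4 and the C7' radical should be arylated by nickel, so one operation builds the ring, two C–C bonds and the C3 and C4 stereocentres under control of C2. The precursor is a β-iodo allyl ether, 3-(allyloxy)-3-aryl-2-iodopropyl acetate, whose benzylic stereocentre derives from a Katsuki–Sharpless epoxidation; the phenols travel as benzyl ethers.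

Key step: step 8

Remark on the chemistry: the iodine-bearing carbon of 9 is drawn as the inversion product of the displacement; either epimer serves, because this centre becomes planar in step 8. The oxolane locants O1, C2–C5, C9 and C7' are also used for the corresponding atoms of the open-chain intermediates where stated.

**Step 1**
Reactants: 1 3,4-bis(benzyloxy)benzaldehyde; 2 triethyl phosphonoacetate
Product: 3 ethyl (E)-3-[3,4-bis(benzyloxy)phenyl]prop-2-enoate
Conditions: NaH, THF, 0 °C to rt
Reagents that add atoms: none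
Why: Horner–Wadsworth–Emmons olefination of an aromatic aldehyde with a stabilised phosphonate anion should give the (E)-enoate; no stereocentre is formed.

**Step 2**
Reactants: 3 ethyl (E)-3-[3,4-bis(benzyloxy)phenyl]prop-2-enoate
Product: 4 (E)-3-[3,4-bis(benzyloxy)phenyl]prop-2-en-1-ol
Conditions: iBu2AlH (2.5 equiv), CH2Cl2, −78 °C
Reagents that add atoms: none
Why: 1,2-reduction of an α,β-unsaturated ester by iBu2AlH at low temperature should give the allylic alcohol without touching the alkene or the benzyl ethers.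

**Step 3**
Reactants: 4 (E)-3-[3,4-bis(benzyloxy)phenyl]prop-2-en-1-ol
Product: 5 [(2S,3S)-3-[3,4-bis(benzyloxy)phenyl]oxiran-2-yl]methanol
Conditions: Ti(OiPr)4 (10 mol%), L-(+)-diethyl tartrate (12 mol%), t-BuOOH (anhydrous, 2 equiv), 4 Å MS, CH2Cl2, −20 °C; non-acidic work-up, used at once
Reagents that add atoms: tert-butyl hydroperoxide, CC(C)(C)OO
Why: Katsuki–Sharpless asymmetric epoxidation of an (E)-allylic alcohol, in which the titanium–L-(+)-tartrate complex delivers oxygen to the alkene face that gives the (2S,3S)-trans-oxirane, so both oxirane carbons are set by the catalyst.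

**Step 4**
Reactants: 5 [(2S,3S)-3-[3,4-bis(benzyloxy)phenyl]oxiran-2-yl]methanol; 6 allyl alcohol
Product: 7 (2S,3R)-3-(allyloxy)-3-[3,4-bis(benzyloxy)phenyl]propane-1,2-diol
Conditions: BF3·OEt2 (10 mol%), allyl alcohol (10 equiv), CH2Cl2, −30 °C
Reagents that add atoms: none
Why: Lewis-acid-catalysed alcoholysis of an aryl oxirane takes place at the benzylic carbon (future C2 of the oxolane) by backside attack of allyl alcohol, so this carbon is inverted to R while the neighbouring carbinol carbon is untouched, and any benzylic epimer from a looser ionisation is a diastereomer that is removed here by chromatography before the neighbouring centre is lost.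

**Step 5**
Reactants: 7 (2S,3R)-3-(allyloxy)-3-[3,4-bis(benzyloxy)phenyl]propane-1,2-diol
Product: 8 (2S,3R)-3-(allyloxy)-3-[3,4-bis(benzyloxy)phenyl]-2-hydroxypropyl acetate
Conditions: AcCl (1.05 equiv), 2,4,6-collidine, CH2Cl2, −78 °C
Reagents that add atoms: acetyl chloride, CC(Cl)=O
Why: Kinetically controlled acylation with an acyl chloride and a hindered pyridine base should select the primary hydroxyl over the secondary one, which sits next to the branched benzylic ether carbon; no stereocentre is affected.

**Step 6**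
Reactants: 8 (2S,3R)-3-(allyloxy)-3-[3,4-bis(benzyloxy)phenyl]-2-hydroxypropyl acetate
Product: 9 (2R,3R)-3-(allyloxy)-3-[3,4-bis(benzyloxy)phenyl]-2-iodopropyl acetate
Conditions: PPh3, I2, imidazole, toluene, 60 °C
Reagents that add atoms: iodine, II
Why: Garegg–Samuelsson (Appel-type) iodination, in which the alkoxyphosphonium iodide should collapse by SN2 with inversion in a non-ionising solvent, and the configuration of this carbon (future C3) does not matter because it becomes the radical centre in step 8.

**Step 7**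
Reactants: 10 1-(benzyloxy)-4-bromo-2-methoxybenzene
Product: 12 [4-(benzyloxy)-3-methoxyphenyl]zinc bromide, via arylmagnesium bromide 11 (not isolated)
Conditions: Mg, LiCl, THF, rt; then ZnBr2, THF, 0 °C; used as a titrated THF solution
Reagents that add atoms: zinc bromide, Br[Zn]Br; magnesium, [Mg] (enters intermediate 11 only)
Why: Magnesium insertion into the aryl bromide (Grignard formation) followed by transmetallation to zinc should give an arylzinc halide that tolerates the acetate of 9 and brings no alkyl halide by-product into step 8.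

**Step 8**
Reactants: 9 (2R,3R)-3-(allyloxy)-3-[3,4-bis(benzyloxy)phenyl]-2-iodopropyl acetate; 12 [4-(benzyloxy)-3-methoxyphenyl]zinc bromide
Product: 13 [(2S,3R,4R)-2-[3,4-bis(benzyloxy)phenyl]-4-{[4-(benzyloxy)-3-methoxyphenyl]methyl}oxolan-3-yl]methyl acetate
Conditions: Ni(py)4Cl2 (10 mol%), s-Bu-pybox (12 mol%), 12 (2.5 equiv), THF, rt
Reagents that add atoms: none
Why: The arylzinc reduces the divalent nickel precatalyst to a low-valent aryl–nickel–pybox species that abstracts iodine from 9, giving a secondary radical at the future C3 and erasing the C–I configuration; this radical adds to the O-allyl alkene (C3–C4 bond), and the primary C7' radical is captured by aryl–nickel to give a trivalent alkyl(aryl)nickel that reductively eliminates the C7'–ring B bond. The closest known reaction type is the nickel-catalysed radical cyclisation–Negishi coupling cascade of β-halo ethers and β-halo acetals carrying O-allyl groups with organozinc halides. The oxolane closes in the 5-exo-trig radical mode. C3 and C4 are set in the chair-like Beckwith–Houk transition state under control of C2: ring A on C2 sits pseudo-equatorial and ends trans to the new C4–C7' bond, while the CH2OAc group on the radical carbon ends cis to it, which gives the 2,3-trans-3,4-cis (2S,3R,4R) array. The step needs ring closure to outrun capture of the secondary radical by nickel (direct arylation, or β-elimination of the allyloxy or acetoxy group) and 5-exo to beat 6-endo closure, which the fast cyclisation of 3-oxahex-5-enyl radicals onto an unsubstituted terminal alkene should secure. The arylzinc halide should leave the acetate and the benzyl ethers untouched at room temperature.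

**Step 9**
Reactants: 13 [(2S,3R,4R)-2-[3,4-bis(benzyloxy)phenyl]-4-{[4-(benzyloxy)-3-methoxyphenyl]methyl}oxolan-3-yl]methyl acetate
Product: 14 [(2S,3R,4R)-2-(3,4-dihydroxyphenyl)-4-[(4-hydroxy-3-methoxyphenyl)methyl]oxolan-3-yl]methyl acetate
Conditions: H2 (1 atm), 10% Pd/C, EtOAc, rt, stopped at full debenzylation
Reagents that add atoms: none
Why: Hydrogenolysis of aryl benzyl ethers over Pd/C in a neutral aprotic solvent is much faster than cleavage of the cyclic benzylic C2–O1 bond, and the acetate and the three stereocentres are not affected.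

**Compound list**

1 | 3,4-bis(benzyloxy)benzaldehyde | O=Cc1ccc(OCc2ccccc2)c(OCc2ccccc2)c1 | starting material
2 | triethyl phosphonoacetate | CCOC(=O)CP(=O)(OCC)OCC | starting material
3 | ethyl (E)-3-[3,4-bis(benzyloxy)phenyl]prop-2-enoate | CCOC(=O)/C=C/c1ccc(OCc2ccccc2)c(OCc2ccccc2)c1 | intermediate
4 | (E)-3-[3,4-bis(benzyloxy)phenyl]prop-2-en-1-ol | OC/C=C/c1ccc(OCc2ccccc2)c(OCc2ccccc2)c1 | intermediate
5 | [(2S,3S)-3-[3,4-bis(benzyloxy)phenyl]oxiran-2-yl]methanol | OC[C@@H]1O[C@H]1c1ccc(OCc2ccccc2)c(OCc2ccccc2)c1 | intermediate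
6 | allyl alcohol (prop-2-en-1-ol) | C=CCO | starting material
7 | (2S,3R)-3-(allyloxy)-3-[3,4-bis(benzyloxy)phenyl]propane-1,2-diol | C=CCO[C@H](c1ccc(OCc2ccccc2)c(OCc2ccccc2)c1)[C@@H](O)CO | intermediate
8 | (2S,3R)-3-(allyloxy)-3-[3,4-bis(benzyloxy)phenyl]-2-hydroxypropyl acetate | C=CCO[C@H](c1ccc(OCc2ccccc2)c(OCc2ccccc2)c1)[C@@H](O)COC(C)=O | intermediate
9 | (2R,3R)-3-(allyloxy)-3-[3,4-bis(benzyloxy)phenyl]-2-iodopropyl acetate | C=CCO[C@H](c1ccc(OCc2ccccc2)c(OCc2ccccc2)c1)[C@H](I)COC(C)=O | intermediate
10 | 1-(benzyloxy)-4-bromo-2-methoxybenzene | COc1cc(Br)ccc1OCc1ccccc1 | starting material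
11 | [4-(benzyloxy)-3-methoxyphenyl]magnesium bromide | COc1cc([Mg]Br)ccc1OCc1ccccc1 | intermediate
12 | [4-(benzyloxy)-3-methoxyphenyl]zinc bromide | COc1cc([Zn]Br)ccc1OCc1ccccc1 | intermediate
13 | [(2S,3R,4R)-2-[3,4-bis(benzyloxy)phenyl]-4-{[4-(benzyloxy)-3-methoxyphenyl]methyl}oxolan-3-yl]methyl acetate | COc1cc(C[C@H]2CO[C@H](c3ccc(OCc4ccccc4)c(OCc4ccccc4)c3)[C@H]2COC(C)=O)ccc1OCc1ccccc1 | intermediate
14 | [(2S,3R,4R)-2-(3,4-dihydroxyphenyl)-4-[(4-hydroxy-3-methoxyphenyl)methyl]oxolan-3-yl]methyl acetate | COc1cc(C[C@H]2CO[C@H](c3ccc(O)c(O)c3)[C@H]2COC(C)=O)ccc1O | target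

**Step count**

Total steps: 9. Longest linear sequence: 8 steps (steps 1–6, 8 and 9, from aldehyde 1); step 7 is a one-step side branch.

**Steps most likely to fail**

Step 8. The secondary radical may be captured by nickel before it cyclises (giving uncyclised arylation or β-elimination), it may abstract hydrogen from the solvent, or turnover with the arylzinc may be slow. The fallback separates the two bond formations. Setting out from 9, an iodine atom-transfer radical cyclisation ((Bu3Sn)2 10 mol%, sunlamp, benzene, 80 °C) should isomerise the secondary iodide through the same 5-exo transition state to [(2S,3R,4R)-2-[3,4-bis(benzyloxy)phenyl]-4-(iodomethyl)oxolan-3-yl]methyl acetate F1. A Negishi coupling of this primary iodide with 12 (Pd2(dba)3, tricyclopentylphosphine, N-methylimidazole, THF/NMP, 80 °C) then forms the C7'–ring B bond and comes back to the route at 13.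

Step 4. The electron-rich ring A may let the oxirane ionise, so that the benzylic carbon is attacked with partial retention, a hydride shifts to give a ketone, or the epoxy alcohol 5 decomposes before use. The fallback avoids any substitution at the benzylic carbon and carries the halogen in from the start.
- Setting out from aldehyde 1, a boron-mediated Evans syn-aldol reaction (Bu2BOTf, i-Pr2NEt, CH2Cl2, −78 to 0 °C) is run with (4S)-4-benzyl-3-(bromoacetyl)-1,3-oxazolidin-2-one F2, itself made from (4S)-4-benzyl-1,3-oxazolidin-2-one with n-BuLi and bromoacetyl bromide.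
- This should give (4S)-4-benzyl-3-[(2S,3R)-3-[3,4-bis(benzyloxy)phenyl]-2-bromo-3-hydroxypropanoyl]-1,3-oxazolidin-2-one F3, with the benzylic carbinol configuration fixed by the auxiliary.
- Acid-catalysed O-allylation (allyl 2,2,2-trichloroacetimidate, cat. TfOH, CH2Cl2/cyclohexane, rt) gives (4S)-4-benzyl-3-[(2S,3R)-3-(allyloxy)-3-[3,4-bis(benzyloxy)phenyl]-2-bromopropanoyl]-1,3-oxazolidin-2-one F4.
- Reductive removal of the auxiliary (LiBH4, MeOH, Et2O, 0 °C) gives (2R,3R)-3-(allyloxy)-3-[3,4-bis(benzyloxy)phenyl]-2-bromopropan-1-ol F5.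
- Acetylation (Ac2O, pyridine) gives (2R,3R)-3-(allyloxy)-3-[3,4-bis(benzyloxy)phenyl]-2-bromopropyl acetate F6.
- This bromide is submitted with 12 to the conditions of step 8 and comes back to the route at 13, bypassing steps 1–6.

Step 6. The acetate carbonyl of 8 may take part in the displacement (acyloxonium ion, then iodide attack at the primary carbon or acetyl shift), or elimination may compete with the slow substitution at this oxygen-flanked carbon. The fallback carries a non-participating silyl ether through the substitution.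
- Setting out from diol 7, selective silylation (TBSCl, imidazole, CH2Cl2, 0 °C) gives (2S,3R)-3-(allyloxy)-3-[3,4-bis(benzyloxy)phenyl]-1-[(tert-butyldimethylsilyl)oxy]propan-2-ol F7.
- The iodination of step 6 then gives tert-butyl{[(2R,3R)-3-(allyloxy)-3-[3,4-bis(benzyloxy)phenyl]-2-iodopropyl]oxy}dimethylsilane F8.
- Desilylation (HF·pyridine, THF/pyridine, 0 °C) gives (2R,3R)-3-(allyloxy)-3-[3,4-bis(benzyloxy)phenyl]-2-iodopropan-1-ol F9.
- Acetylation (Ac2O, pyridine, 0 °C) comes back to the route at 9.

**Further compounds**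

F1 | step 8 | [(2S,3R,4R)-2-[3,4-bis(benzyloxy)phenyl]-4-(iodomethyl)oxolan-3-yl]methyl acetate | IC[C@H]1CO[C@H](c2ccc(OCc3ccccc3)c(OCc3ccccc3)c2)[C@H]1COC(C)=O
F2 | step 4 | (4S)-4-benzyl-3-(bromoacetyl)-1,3-oxazolidin-2-one | O=C1OC[C@H](Cc2ccccc2)N1C(=O)CBr
F3 | step 4 | (4S)-4-benzyl-3-[(2S,3R)-3-[3,4-bis(benzyloxy)phenyl]-2-bromo-3-hydroxypropanoyl]-1,3-oxazolidin-2-one | O=C1OC[C@H](Cc2ccccc2)N1C(=O)[C@@H](Br)[C@H](O)c1ccc(OCc2ccccc2)c(OCc2ccccc2)c1
F4 | step 4 | (4S)-4-benzyl-3-[(2S,3R)-3-(allyloxy)-3-[3,4-bis(benzyloxy)phenyl]-2-bromopropanoyl]-1,3-oxazolidin-2-one | O=C1OC[C@H](Cc2ccccc2)N1C(=O)[C@@H](Br)[C@H](OCC=C)c1ccc(OCc2ccccc2)c(OCc2ccccc2)c1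
F5 | step 4 | (2R,3R)-3-(allyloxy)-3-[3,4-bis(benzyloxy)phenyl]-2-bromopropan-1-ol | C=CCO[C@H](c1ccc(OCc2ccccc2)c(OCc2ccccc2)c1)[C@H](Br)CO
F6 | step 4 | (2R,3R)-3-(allyloxy)-3-[3,4-bis(benzyloxy)phenyl]-2-bromopropyl acetate | C=CCO[C@H](c1ccc(OCc2ccccc2)c(OCc2ccccc2)c1)[C@H](Br)COC(C)=O
F7 | step 6 | (2S,3R)-3-(allyloxy)-3-[3,4-bis(benzyloxy)phenyl]-1-[(tert-butyldimethylsilyl)oxy]propan-2-ol | C=CCO[C@H](c1ccc(OCc2ccccc2)c(OCc2ccccc2)c1)[C@@H](O)CO[Si](C)(C)C(C)(C)C
F8 | step 6 | tert-butyl{[(2R,3R)-3-(allyloxy)-3-[3,4-bis(benzyloxy)phenyl]-2-iodopropyl]oxy}dimethylsilane | C=CCO[C@H](c1ccc(OCc2ccccc2)c(OCc2ccccc2)c1)[C@H](I)CO[Si](C)(C)C(C)(C)C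
F9 | step 6 | (2R,3R)-3-(allyloxy)-3-[3,4-bis(benzyloxy)phenyl]-2-iodopropan-1-ol | C=CCO[C@H](c1ccc(OCc2ccccc2)c(OCc2ccccc2)c1)[C@H](I)CO
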